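**Retrosynthetic overview**

1. Ring A is the cyclohexane, numbered C1 (quaternary, with O1 and the carboxyl carbon C7), C2, C3 (free OH), C4 (succinate), C5 (caffeate), C6. The chain C3–C2–C1(C7)(O1)–C6–C5 is the carbon skeleton of citric acid; only C4 is foreign, so one bond, C4–C5, closes the ring.
2. Late stage, backwards: global acidolysis ⇐ O1 caffeate ⇐ opening of the O1/C7 formaldehyde acetal lactone ⇐ masking of O3 ⇐ equatorial hydride delivery to the C3 ketone ⇐ O5 caffeate; both caffeates come from one batch of a protected caffeoyl chloride.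
3. Key disconnection: C4–C5, by an (S)-proline-catalysed intramolecular aldol of a keto aldehyde that already carries the succinate on C4; it sets C4 and C5 relative to C1.
4. Keto aldehyde ⇐ citric acid: dioxolanone, cyclic anhydride, desymmetrising thiolysis (sets C1), diazoketone (C4 from (trimethylsilyl)diazomethane), O–H insertion into mono-tert-butyl succinate, thioester-to-aldehyde reduction.
5. Ring order: the dioxolanone (a protecting ring) first, ring A second. The C3 ketone is reduced before O1 is freed, because a C3 ketone flanked by acyloxy groups on C1 and C5 would eliminate.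

Key step: step 7

Assumption: the sense of induction of the cinchona catalyst on spiro anhydride 4 is not established, so the route is written for the catalyst that delivers (4S)-6 and the quinidine-derived pseudoenantiomer is taken if the quinine-derived one favours the antipode; in the same way (R)-proline replaces (S)-proline in step 7 if the catalyst and the preset C1 centre prove mismatched.
Abbreviations: PMB = 4-methoxybenzyl; Caf(PMB)2 = (2E)-3-{3,4-bis[(4-methoxybenzyl)oxy]phenyl}prop-2-enoyl; THP = oxan-2-yl (introduced as a mixture of epimers at the acetal carbon and removed in the last step).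

**Step 1**
Reactants: 1 citric acid; 2 paraformaldehyde
Product: 3 2,2'-(5-oxo-1,3-dioxolane-4,4-diyl)diacetic acid
Conditions: (CH2O)n (1.2 equiv), neat melt, 140 °C; recrystallise from H2O
Reagents that add atoms: none
Why: Acetalisation of the α-hydroxy acid unit with formaldehyde (1,3-dioxolan-4-one formation) ties O1 and C7 into one ring and leaves the two acetic acid arms free.

**Step 2**
Reactants: 3 2,2'-(5-oxo-1,3-dioxolane-4,4-diyl)diacetic acid
Product: 4 1,3,8-trioxaspiro[4.5]decane-4,7,9-trione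
Conditions: Ac2O, 70 °C; evaporate
Reagents that add atoms: none
Why: Dehydration of a 3,3-disubstituted glutaric acid with acetic anhydride gives the six-membered cyclic anhydride, which keeps a mirror plane so that its two carbonyl groups are enantiotopic.

**Step 3**
Reactants: 4 1,3,8-trioxaspiro[4.5]decane-4,7,9-trione; 5 phenylmethanethiol
Product: 6 2-[(4S)-4-[2-(benzylsulfanyl)-2-oxoethyl]-5-oxo-1,3-dioxolan-4-yl]acetic acid
Conditions: BnSH (1.05 equiv), N-(9-deoxy-epi-quinin-9-yl)-3,5-bis(trifluoromethyl)benzenesulfonamide (10 mol%), MTBE, 0 °C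
Reagents that add atoms: none
Why: Catalytic desymmetrising thiolysis of a prochiral cyclic anhydride, in which the quinuclidine nitrogen activates the thiol as a general base and the sulfonamide N–H binds one enantiotopic carbonyl, whose opening sets C1; the anhydride is far more electrophilic than the dioxolanone carbonyl.

**Step 4**
Reactants: 6 2-[(4S)-4-[2-(benzylsulfanyl)-2-oxoethyl]-5-oxo-1,3-dioxolan-4-yl]acetic acid; 7 (trimethylsilyl)diazomethane
Product: 9 S-benzyl 2-[(4S)-4-(3-diazo-2-oxopropyl)-5-oxo-1,3-dioxolan-4-yl]ethanethioate, via acid chloride 8 (not isolated)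
Conditions: (COCl)2, DMF (cat.), CH2Cl2, 0 °C → rt, evaporate; then TMSCHN2 (2.2 equiv), MeCN/THF, 0 °C → rt
Reagents that add atoms: none
Why: Acylation of the diazoalkane by an acid chloride (first stage of the Arndt–Eistert sequence) gives the α-diazoketone whose diazo carbon becomes C4, and the thioester and dioxolanone tolerate oxalyl chloride and the weakly nucleophilic diazoalkane.

**Step 5**
Reactants: 9 S-benzyl 2-[(4S)-4-(3-diazo-2-oxopropyl)-5-oxo-1,3-dioxolan-4-yl]ethanethioate; 10 4-tert-butoxy-4-oxobutanoic acid (mono-tert-butyl succinate)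
Product: 11 1-{3-[(4S)-4-[2-(benzylsulfanyl)-2-oxoethyl]-5-oxo-1,3-dioxolan-4-yl]-2-oxopropyl} 4-tert-butyl butanedioate
Conditions: 10 (1.5 equiv), Rh2(OAc)4 (1 mol%), CH2Cl2, rt, slow addition of 9
Reagents that add atoms: none
Why: Rhodium carbenoid O–H insertion into a carboxylic acid turns the terminal diazoketone into the acyloxymethyl ketone with loss of N2, and the thioester sulfur is too poor a donor to intercept the carbenoid.

**Step 6**
Reactants: 11 1-{3-[(4S)-4-[2-(benzylsulfanyl)-2-oxoethyl]-5-oxo-1,3-dioxolan-4-yl]-2-oxopropyl} 4-tert-butyl butanedioate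
Product: 12 4-tert-butyl 1-{2-oxo-3-[(4R)-5-oxo-4-(2-oxoethyl)-1,3-dioxolan-4-yl]propyl} butanedioate
Conditions: Et3SiH (3 equiv), 10% Pd/C, acetone, rt
Reagents that add atoms: none
Why: Fukuyama reduction, in which palladium inserts into the C–S bond and the silane delivers hydride, converts the thioester into the aldehyde without touching the ketone, the esters or the acetal lactone (the descriptor changes from S to R only through the priority change).

**Step 7**
Reactants: 12 4-tert-butyl 1-{2-oxo-3-[(4R)-5-oxo-4-(2-oxoethyl)-1,3-dioxolan-4-yl]propyl} butanedioate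
Product: 13 4-tert-butyl 1-[(5R,8S,9R)-9-hydroxy-4,7-dioxo-1,3-dioxaspiro[4.5]decan-8-yl] butanedioate
Conditions: (S)-proline (30 mol%), DMSO (0.05 M), 23 °C
Reagents that add atoms: none
Why: Proposed new method: (S)-proline condenses reversibly with the C3 ketone; of the two possible enamines only C3=C4, on the oxygen-bearing side, can reach the C5 aldehyde through a six-membered transition state, the carboxylic acid hydrogen-bonds the aldehyde oxygen, C4 adds to C5, and hydrolysis of the iminium ion releases ketol 13 and the catalyst. The closest known reactions are the Hajos–Parrish cyclisation, which has the same enolendo topology, and proline-catalysed intermolecular aldols of hydroxyacetone-type donors, but an acyloxymethyl ketone closing onto its own aldehyde has not been described. Ring A is closed in the 6-(enolendo)-exo-trig mode. C5 is set by the aldehyde face that the catalyst presents: transposing the Houk–List arrangement (anti enamine, acid-bound aldehyde oxygen) to this tethered case, in which the aldehyde substituent C6 must lie gauche to C3, should put C4 on the Si face with (S)-proline and give 9R (5R in ring A numbering), with the hydroxyl cis to C7 and trans to O1 of the preset centre C1. C4 is set under thermodynamic control, because it stays epimerisable between the ketone and its ester oxygen, and that oxygen should end up equatorial and anti to the C5 hydroxyl. The step needs regioselective enamine use and no β-elimination of O1 or of the new hydroxyl: ring strain excludes the C2 enamine (it could only close a cyclobutane), the quaternary C1 shields the aldehyde enamine from intermolecular aldolisation, the medium holds no strong base, and the wanted isomer is also the most stable chair (O1 axial, the C4 and C5 oxygens equatorial), on which retro-aldol equilibration would converge.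

**Step 8**
Reactants: 14 caffeic acid
Product: 16 (2E)-3-{3,4-bis[(4-methoxybenzyl)oxy]phenyl}prop-2-enoic acid, via tris-PMB ester 15 (not isolated)
Conditions: PMBCl (3.3 equiv), K2CO3, Bu4NI (cat.), DMF, 60 °C; then NaOH, THF/MeOH/H2O, 50 °C; then 1 M HCl to pH 3, 0 °C
Reagents that add atoms: 4-methoxybenzyl chloride COc1ccc(CCl)cc1; sodium hydroxide [Na+].[OH-]
Why: Williamson alkylation of both phenols and the carboxylate followed by saponification of the PMB ester gives the acid with base-stable, acid-labile phenol protection.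

**Step 9**
Reactants: 16 (2E)-3-{3,4-bis[(4-methoxybenzyl)oxy]phenyl}prop-2-enoic acid
Product: 17 (2E)-3-{3,4-bis[(4-methoxybenzyl)oxy]phenyl}prop-2-enoyl chloride
Conditions: 1-chloro-N,N,2-trimethylprop-1-en-1-amine (1.1 equiv), CH2Cl2, 0 °C → rt; evaporate, triturate with hexane; one batch sized for steps 10 and 14, kept under argon at −20 °C
Reagents that add atoms: 1-chloro-N,N,2-trimethylprop-1-en-1-amine CC(C)=C(Cl)N(C)C
Why: Acid chloride formation with the α-chloro enamine (Ghosez reagent) runs under neutral conditions and releases only a neutral amide, never HCl, so the acid-labile aryl PMB ethers survive and the conjugated acid chloride can be stored for both acylations.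

**Step 10**
Reactants: 13 4-tert-butyl 1-[(5R,8S,9R)-9-hydroxy-4,7-dioxo-1,3-dioxaspiro[4.5]decan-8-yl] butanedioate; 17 (2E)-3-{3,4-bis[(4-methoxybenzyl)oxy]phenyl}prop-2-enoyl chloride
Product: 18 1-[(5R,8S,9R)-9-{[Caf(PMB)2]oxy}-4,7-dioxo-1,3-dioxaspiro[4.5]decan-8-yl] 4-tert-butyl butanedioate
Conditions: 17 (1.5 equiv), pyridine (3 equiv), CH2Cl2, 0 °C
Reagents that add atoms: none
Why: Acylation of the equatorial secondary alcohol with the acid chloride, with pyridine as the only base so that the β-acyloxy ketone formed is not driven into E1cB elimination.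

**Step 11**
Reactants: 18 1-[(5R,8S,9R)-9-{[Caf(PMB)2]oxy}-4,7-dioxo-1,3-dioxaspiro[4.5]decan-8-yl] 4-tert-butyl butanedioate
Product: 19 1-[(5S,7R,8R,9R)-9-{[Caf(PMB)2]oxy}-7-hydroxy-4-oxo-1,3-dioxaspiro[4.5]decan-8-yl] 4-tert-butyl butanedioate
Conditions: LiBH(sec-Bu)3 (1.05 equiv), THF, −78 °C; AcOH quench at −78 °C
Reagents that add atoms: none
Why: Diastereoselective ketone reduction by a bulky trialkylborohydride: in the chair with the C4 and C5 esters equatorial and O1 axial the axial face of C3 is blocked by O1, so hydride should enter equatorially and give the axial 3-alcohol cis to O1 and to the succinate, while the cold acidic quench prevents 4→3 acyl migration and esters, lactone and cinnamate are not reduced at −78 °C.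

**Step 12**
Reactants: 19 1-[(5S,7R,8R,9R)-9-{[Caf(PMB)2]oxy}-7-hydroxy-4-oxo-1,3-dioxaspiro[4.5]decan-8-yl] 4-tert-butyl butanedioate
Product: 20 1-[(5S,7R,8R,9R)-9-{[Caf(PMB)2]oxy}-7-[(2RS)-oxan-2-yloxy]-4-oxo-1,3-dioxaspiro[4.5]decan-8-yl] 4-tert-butyl butanedioate
Conditions: 3,4-dihydro-2H-pyran (3 equiv), PPTS (10 mol%), CH2Cl2, rt
Reagents that add atoms: 3,4-dihydro-2H-pyran C1=COCCC1
Why: Acid-catalysed addition of the alcohol to the enol ether (tetrahydropyranyl ether formation) masks O3 with a group that cannot migrate, so the neighbouring succinate cannot shift to O3 in the basic step 13 and O3 is not acylated in step 14.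

**Step 13**
Reactants: 20 1-[(5S,7R,8R,9R)-9-{[Caf(PMB)2]oxy}-7-[(2RS)-oxan-2-yloxy]-4-oxo-1,3-dioxaspiro[4.5]decan-8-yl] 4-tert-butyl butanedioate
Product: 21 4-methoxybenzyl (1S,3R,4R,5R)-5-{[Caf(PMB)2]oxy}-4-[(4-tert-butoxy-4-oxobutanoyl)oxy]-1-hydroxy-3-[(2RS)-oxan-2-yloxy]cyclohexane-1-carboxylate
Conditions: PMBOH (5 equiv), NaH (0.2 equiv), THF, −20 → 0 °C; AcOH quench
Reagents that add atoms: 4-methoxybenzyl alcohol COc1ccc(CO)cc1
Why: Alkoxide transesterification of a 1,3-dioxolan-4-one: the acyloxy-acetal carbonyl C7 is an activated ester whose leaving group collapses to formaldehyde and the tertiary alkoxide, so catalytic sodium 4-methoxybenzyloxide should open it in preference to the hindered secondary succinate and the conjugated caffeate, leaving C7 as an acid-labile ester and O1 free.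

**Step 14**
Reactants: 21 4-methoxybenzyl (1S,3R,4R,5R)-5-{[Caf(PMB)2]oxy}-4-[(4-tert-butoxy-4-oxobutanoyl)oxy]-1-hydroxy-3-[(2RS)-oxan-2-yloxy]cyclohexane-1-carboxylate; 17 (2E)-3-{3,4-bis[(4-methoxybenzyl)oxy]phenyl}prop-2-enoyl chloride
Product: 22 4-methoxybenzyl (1S,3R,4R,5R)-1,5-bis{[Caf(PMB)2]oxy}-4-[(4-tert-butoxy-4-oxobutanoyl)oxy]-3-[(2RS)-oxan-2-yloxy]cyclohexane-1-carboxylate
Conditions: 17 (3 equiv), DMAP (1 equiv), pyridine, CH2Cl2, 40 °C
Reagents that add atoms: none
Why: DMAP-promoted acylation of the tertiary α-hydroxy ester with excess acid chloride is the standard entry to 1-O-acyl quinates, and no other hydroxyl is free.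

**Step 15**
Reactants: 22 4-methoxybenzyl (1S,3R,4R,5R)-1,5-bis{[Caf(PMB)2]oxy}-4-[(4-tert-butoxy-4-oxobutanoyl)oxy]-3-[(2RS)-oxan-2-yloxy]cyclohexane-1-carboxylate
Product: 23 (1S,3R,4R,5R)-4-[(3-carboxypropanoyl)oxy]-1,5-bis{[(2E)-3-(3,4-dihydroxyphenyl)prop-2-enoyl]oxy}-3-hydroxycyclohexane-1-carboxylic acid
Conditions: TFA/CH2Cl2 (1:1), anisole (30 equiv), H2O (10 equiv), 0 °C → rt; reversed-phase chromatography
Reagents that add atoms: none
Why: Acidolysis: trifluoroacetic acid cleaves the four aryl PMB ethers, the PMB ester and the tert-butyl ester through stabilised cations that anisole traps and hydrolyses the tetrahydropyranyl acetal, while the four carboxylic esters of the target neither cleave nor migrate in acid.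

**Compound list**

1 | citric acid | OC(=O)CC(O)(CC(=O)O)C(=O)O | starting material
2 | paraformaldehyde (formaldehyde) | C=O | starting material
3 | 2,2'-(5-oxo-1,3-dioxolane-4,4-diyl)diacetic acid | O=C(O)CC1(CC(=O)O)OCOC1=O | intermediate
4 | 1,3,8-trioxaspiro[4.5]decane-4,7,9-trione | O=C1CC2(CC(=O)O1)OCOC2=O | intermediate
5 | phenylmethanethiol | SCc1ccccc1 | starting material
6 | 2-[(4S)-4-[2-(benzylsulfanyl)-2-oxoethyl]-5-oxo-1,3-dioxolan-4-yl]acetic acid | O=C(SCc1ccccc1)C[C@]1(CC(=O)O)OCOC1=O | intermediate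
7 | (trimethylsilyl)diazomethane | C[Si](C)(C)C=[N+]=[N-] | starting material
8 | S-benzyl 2-[(4R)-4-(2-chloro-2-oxoethyl)-5-oxo-1,3-dioxolan-4-yl]ethanethioate | O=C(SCc1ccccc1)C[C@]1(CC(=O)Cl)OCOC1=O | intermediate
9 | S-benzyl 2-[(4S)-4-(3-diazo-2-oxopropyl)-5-oxo-1,3-dioxolan-4-yl]ethanethioate | O=C(SCc1ccccc1)C[C@]1(CC(=O)C=[N+]=[N-])OCOC1=O | intermediate
10 | 4-tert-butoxy-4-oxobutanoic acid (mono-tert-butyl succinate) | OC(=O)CCC(=O)OC(C)(C)C | starting material
11 | 1-{3-[(4S)-4-[2-(benzylsulfanyl)-2-oxoethyl]-5-oxo-1,3-dioxolan-4-yl]-2-oxopropyl} 4-tert-butyl butanedioate | O=C(SCc1ccccc1)C[C@]1(CC(=O)COC(=O)CCC(=O)OC(C)(C)C)OCOC1=O | intermediate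
12 | 4-tert-butyl 1-{2-oxo-3-[(4R)-5-oxo-4-(2-oxoethyl)-1,3-dioxolan-4-yl]propyl} butanedioate | O=CC[C@]1(CC(=O)COC(=O)CCC(=O)OC(C)(C)C)OCOC1=O | intermediate
13 | 4-tert-butyl 1-[(5R,8S,9R)-9-hydroxy-4,7-dioxo-1,3-dioxaspiro[4.5]decan-8-yl] butanedioate | O=C1OCO[C@]12CC(=O)[C@@H](OC(=O)CCC(=O)OC(C)(C)C)[C@H](O)C2 | intermediate
14 | caffeic acid | OC(=O)/C=C/c1ccc(O)c(O)c1 | starting material
15 | 4-methoxybenzyl (2E)-3-{3,4-bis[(4-methoxybenzyl)oxy]phenyl}prop-2-enoate | COc1ccc(COC(=O)/C=C/c2ccc(OCc3ccc(OC)cc3)c(OCc3ccc(OC)cc3)c2)cc1 | intermediate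
16 | (2E)-3-{3,4-bis[(4-methoxybenzyl)oxy]phenyl}prop-2-enoic acid | OC(=O)/C=C/c1ccc(OCc2ccc(OC)cc2)c(OCc2ccc(OC)cc2)c1 | intermediate
17 | (2E)-3-{3,4-bis[(4-methoxybenzyl)oxy]phenyl}prop-2-enoyl chloride | O=C(Cl)/C=C/c1ccc(OCc2ccc(OC)cc2)c(OCc2ccc(OC)cc2)c1 | intermediate
18 | 1-[(5R,8S,9R)-9-{[Caf(PMB)2]oxy}-4,7-dioxo-1,3-dioxaspiro[4.5]decan-8-yl] 4-tert-butyl butanedioate | O=C1OCO[C@]12CC(=O)[C@@H](OC(=O)CCC(=O)OC(C)(C)C)[C@H](OC(=O)/C=C/c1ccc(OCc3ccc(OC)cc3)c(OCc3ccc(OC)cc3)c1)C2 | intermediate
19 | 1-[(5S,7R,8R,9R)-9-{[Caf(PMB)2]oxy}-7-hydroxy-4-oxo-1,3-dioxaspiro[4.5]decan-8-yl] 4-tert-butyl butanedioate | O=C1OCO[C@]12C[C@@H](O)[C@@H](OC(=O)CCC(=O)OC(C)(C)C)[C@H](OC(=O)/C=C/c1ccc(OCc3ccc(OC)cc3)c(OCc3ccc(OC)cc3)c1)C2 | intermediate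
20 | 1-[(5S,7R,8R,9R)-9-{[Caf(PMB)2]oxy}-7-[(2RS)-oxan-2-yloxy]-4-oxo-1,3-dioxaspiro[4.5]decan-8-yl] 4-tert-butyl butanedioate (acetal carbon unassigned, both epimers) | O=C1OCO[C@]12C[C@@H](OC3CCCCO3)[C@@H](OC(=O)CCC(=O)OC(C)(C)C)[C@H](OC(=O)/C=C/c1ccc(OCc3ccc(OC)cc3)c(OCc3ccc(OC)cc3)c1)C2 | intermediate
21 | 4-methoxybenzyl (1S,3R,4R,5R)-5-{[Caf(PMB)2]oxy}-4-[(4-tert-butoxy-4-oxobutanoyl)oxy]-1-hydroxy-3-[(2RS)-oxan-2-yloxy]cyclohexane-1-carboxylate | COc1ccc(COC(=O)[C@]2(O)C[C@@H](OC3CCCCO3)[C@@H](OC(=O)CCC(=O)OC(C)(C)C)[C@H](OC(=O)/C=C/c3ccc(OCc4ccc(OC)cc4)c(OCc4ccc(OC)cc4)c3)C2)cc1 | intermediate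
22 | 4-methoxybenzyl (1S,3R,4R,5R)-1,5-bis{[Caf(PMB)2]oxy}-4-[(4-tert-butoxy-4-oxobutanoyl)oxy]-3-[(2RS)-oxan-2-yloxy]cyclohexane-1-carboxylate | COc1ccc(COC(=O)[C@]2(OC(=O)/C=C/c3ccc(OCc4ccc(OC)cc4)c(OCc4ccc(OC)cc4)c3)C[C@@H](OC3CCCCO3)[C@@H](OC(=O)CCC(=O)OC(C)(C)C)[C@H](OC(=O)/C=C/c3ccc(OCc4ccc(OC)cc4)c(OCc4ccc(OC)cc4)c3)C2)cc1 | intermediate
23 | (1S,3R,4R,5R)-4-[(3-carboxypropanoyl)oxy]-1,5-bis{[(2E)-3-(3,4-dihydroxyphenyl)prop-2-enoyl]oxy}-3-hydroxycyclohexane-1-carboxylic acid | O=C(O)CCC(=O)O[C@@H]1[C@H](O)C[C@@](OC(=O)/C=C/c2ccc(O)c(O)c2)(C(=O)O)C[C@H]1OC(=O)/C=C/c1ccc(O)c(O)c1 | target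

**Step count and risks**

Total step count: 15. Longest linear sequence: 13 (steps 1–7 and 10–15, from citric acid); steps 8 and 9 are a two-step side branch from caffeic acid.

Steps most likely to fail:

1. Step 7 (proposed new method). The aldehyde may engage the catalyst faster than the ketone and lose O1 by β-elimination (with collapse of the acetal lactone), the ketol may dehydrate, or the facial selectivity at C5 may be poor. Fallback (known chemistry, stepwise Mukaiyama aldol): setting out from thioester 11, TBSOTf/Et3N in CH2Cl2 at 0 °C should enolise the ketone on the acyloxy side and give the silyl enol ether thioester F1. Fukuyama reduction (Et3SiH, 10% Pd/C, acetone) then gives the silyl enol ether aldehyde F2, and BF3·OEt2 in CH2Cl2 at −78 °C closes the same C4–C5 bond by an intramolecular Mukaiyama aldol. After aqueous work-up and equilibration of C4 this returns to ketol 13.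

2. Step 3. The two enantiotopic anhydride carbonyls differ only through a ring oxygen versus a ring carbonyl on the spiro centre, so discrimination by the catalyst may be poor. Fallback (classical resolution): setting out from anhydride 4, uncatalysed opening with BnSH and Et3N gives the racemic hemithioester F3. Crystallisation with 1-phenylethylamine (the enantiomer whose salt of the wanted acid is the less soluble one) from ethyl acetate gives the diastereomeric ammonium salt F4, and cold dilute HCl liberates acid 6.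

3. Step 13. Transesterification at the succinate or caffeate esters, or conjugate addition of the alkoxide, may compete with opening of the acetal lactone. Fallback (neutral hydrolysis, then esterification): setting out from 20, Me3SnOH in 1,2-dichloroethane at 60 °C should hydrolyse only the activated lactone and release formaldehyde to give the hydroxy acid F5. Treating F5 with 4-methoxybenzyl 2,2,2-trichloroacetimidate in CH2Cl2 at rt, without added acid, esterifies the carboxylic acid only and returns to 21.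

**Further compounds**

F1 | step 7 | 1-{(1Z)-3-[(4S)-4-[2-(benzylsulfanyl)-2-oxoethyl]-5-oxo-1,3-dioxolan-4-yl]-2-[(tert-butyldimethylsilyl)oxy]prop-1-en-1-yl} 4-tert-butyl butanedioate | O=C(SCc1ccccc1)C[C@]1(C/C(O[Si](C)(C)C(C)(C)C)=C/OC(=O)CCC(=O)OC(C)(C)C)OCOC1=O
F2 | step 7 | 4-tert-butyl 1-{(1Z)-2-[(tert-butyldimethylsilyl)oxy]-3-[(4S)-5-oxo-4-(2-oxoethyl)-1,3-dioxolan-4-yl]prop-1-en-1-yl} butanedioate | O=CC[C@]1(C/C(O[Si](C)(C)C(C)(C)C)=C/OC(=O)CCC(=O)OC(C)(C)C)OCOC1=O
F3 | step 3 | racemic 2-[4-[2-(benzylsulfanyl)-2-oxoethyl]-5-oxo-1,3-dioxolan-4-yl]acetic acid | O=C(SCc1ccccc1)CC1(CC(=O)O)OCOC1=O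
F4 | step 3 | 1-phenylethanaminium 2-[(4S)-4-[2-(benzylsulfanyl)-2-oxoethyl]-5-oxo-1,3-dioxolan-4-yl]acetate (the structure does not show the hand of the amine) | O=C(SCc1ccccc1)C[C@]1(CC(=O)[O-])OCOC1=O.CC([NH3+])c1ccccc1
F5 | step 13 | (1S,3R,4R,5R)-5-{[Caf(PMB)2]oxy}-4-[(4-tert-butoxy-4-oxobutanoyl)oxy]-1-hydroxy-3-[(2RS)-oxan-2-yloxy]cyclohexane-1-carboxylic acid | OC(=O)[C@]1(O)C[C@@H](OC2CCCCO2)[C@@H](OC(=O)CCC(=O)OC(C)(C)C)[C@H](OC(=O)/C=C/c2ccc(OCc3ccc(OC)cc3)c(OCc3ccc(OC)cc3)c2)C1
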